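Ring A carries oxygen on C5, C7 and C8a, the 1,3,5-pattern of a folded triketide, and C8, the carbon between C7 and C8a, carries the piperidine. Everything rests on disconnecting ring A at C8–C8a: an intramolecular Claisen condensation in which the carbanion next to the piperidine acylates the ester end of the chain. One operation closes the carbocycle, aromatises it and delivers the C5 oxygen as its methyl ether; the stereocentre is bought. The precursor is methyl (E)-3-methoxy-5-oxohex-2-enoate carrying (R)-1-Boc-piperidin-2-yl on C6. Ring C follows by iodination, Stille acetylation, enolate benzoylation and acid ring closure.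

Key step: step 2

Remark: the only stereocentre, C2' of the piperidine, is (R) in the target and is carried unchanged from commercial acid 1 (the side-chain CH2 of 1 becomes aromatic C8, and the descriptor stays R); the free base 17, a benzylic amine beside a phenol, is assumed to be best handled cold and stored as a salt.

Numbering used below: C1–C6 for the hexenoate chain of 5 (C1 = ester carbon), flavone numbering for ring A, C2' for the piperidine carbon.

Step 1
Reactants: 1 (R)-2-[1-(tert-butoxycarbonyl)piperidin-2-yl]acetic acid; 2 methyl (E)-3-methoxybut-2-enoate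
Product: 5 methyl (R,E)-6-[1-(tert-butoxycarbonyl)piperidin-2-yl]-3-methoxy-5-oxohex-2-enoate, via acyl imidazolide 3 (not isolated), via lithium dienolate 4 (not isolated)
Conditions: 1, 1,1'-carbonyldiimidazole (1.1 equiv), THF, 20 °C, N2 purge; add to 4 [2 (3.3 equiv), LiN(iPr)2 (3.3 equiv), THF, −78 °C], −78 °C; AcOH, −78 °C
Reagents that add atoms: none
Why: Claisen-type C-acylation of a lithium ester dienolate by an N-acylimidazole, in which the γ-carbon of 4 (an enol-ether terminus) is the nucleophilic site, the E β-methoxyacrylate geometry is regenerated, the excess dienolate holds the product as its C4 enolate so that no second addition occurs, and the cold acetic acid quench leaves no time for that enolate to lactonise.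

Step 2
Reactants: 5 methyl (R,E)-6-[1-(tert-butoxycarbonyl)piperidin-2-yl]-3-methoxy-5-oxohex-2-enoate
Product: 8 tert-butyl (R)-2-(2,6-dihydroxy-4-methoxyphenyl)piperidine-1-carboxylate, via dilithium dianion 6 (not isolated), via cyclohexadienone enolate 7 (not isolated)
Conditions: add 5 to LiN(iPr)2 (2.5 equiv), THF, −78 °C; −78 → −20 °C; AcOH, −78 °C
Reagents that add atoms: none
Why: LiN(iPr)2 removes first the C4 proton (between the ketone and the β-methoxyacrylate) and then a C6 proton; the terminal C6 carbon of dianion 6 adds to the ester carbonyl C1, methoxide leaves to give 7, and loss of the remaining C6 proton aromatises the ring to the bis-phenoxide, which the acid quench protonates to 8. The closest known reaction type is the Dieckmann-type (intramolecular Claisen) acylation at the terminal carbon of a 1,3-dicarbonyl dianion, the laboratory form of polyketide ring closure to phloroglucinols. Ring A closes in the 6-(enolexo)-exo-trig mode, C6 being the enolate carbon and the ester C=O lying outside the new ring. No stereocentre is created; C2' is a spectator and keeps its (R) configuration as long as no bond to it breaks. Two selectivities are needed: carbon C6 rather than the ketone oxygen must be acylated (oxygen attack would give a 2-pyranone), and ring closure must outrun β-elimination of the carbamate nitrogen from the C6 carbanion. The substrate secures the first through its E enol ether, which holds C1 on the same side as C4 within reach of C6 and leaves the terminal carbon as the most nucleophilic site of the dianion, and the second through a fully substituted tert-butyl carbamate nitrogen, a poor leaving group between −78 and −20 °C, while aromatisation makes the C–C closure irreversible.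

Step 3
Reactants: 8 tert-butyl (R)-2-(2,6-dihydroxy-4-methoxyphenyl)piperidine-1-carboxylate
Product: 9 tert-butyl (R)-2-(2,6-dihydroxy-3-iodo-4-methoxyphenyl)piperidine-1-carboxylate
Conditions: N-iodosuccinimide (1.0 equiv), MeCN/CH2Cl2, −40 → 0 °C, dark
Reagents that add atoms: N-iodosuccinimide, O=C1CCC(=O)N1I
Why: Electrophilic aromatic iodination of a phloroglucinol-type ring in which the two free positions are equivalent by symmetry and each is ortho to OMe, ortho to one OH and para to the other, so one equivalent of reagent should give a single mono-iodide under neutral conditions that leave the carbamate and the benzylic C–N bond alone.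

Step 4
Reactants: 9 tert-butyl (R)-2-(2,6-dihydroxy-3-iodo-4-methoxyphenyl)piperidine-1-carboxylate; 10 tributyl(1-ethoxyvinyl)stannane
Product: 12 tert-butyl (R)-2-(3-acetyl-2,6-dihydroxy-4-methoxyphenyl)piperidine-1-carboxylate, via enol ether 11 (not isolated)
Conditions: 10 (1.5 equiv), Pd(PPh3)4 (5 mol %), toluene, 95 °C; then HCl (1 M, aq), THF, 0 °C
Reagents that add atoms: water, O
Why: Stille coupling of the aryl iodide with an α-ethoxyvinylstannane as a masked acetyl group, followed by hydrolysis of the enol ether, which tolerates free phenols, cleaves the enol ether far faster than the tert-butyl carbamate in cold dilute acid, and brings in the acetyl group without a Lewis acid that could ionise the benzylic C–N bond.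

Step 5
Reactants: 12 tert-butyl (R)-2-(3-acetyl-2,6-dihydroxy-4-methoxyphenyl)piperidine-1-carboxylate; 13 benzoyl chloride
Product: 15 tert-butyl (R)-2-[2,6-dihydroxy-4-methoxy-3-(3-oxo-3-phenylpropanoyl)phenyl]piperidine-1-carboxylate, via trilithium trianion 14 (not isolated)
Conditions: LiN(SiMe3)2 (5 equiv), THF, −78 → −10 °C; 13 (1.05 equiv), −78 → 20 °C; HCl (1 M, aq), 0 °C
Reagents that add atoms: none
Why: Direct C-aroylation of the lithium enolate of an o-hydroxyacetophenone polyanion, the one-flask form of the Baker–Venkataraman route to 1-(2-hydroxyaryl)-1,3-diketones, in which the lithium phenoxides are poor nucleophiles in THF at −78 °C while the enolate carbon takes the acid chloride and the excess base turns the product into its unreactive enolate.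

Step 6
Reactants: 15 tert-butyl (R)-2-[2,6-dihydroxy-4-methoxy-3-(3-oxo-3-phenylpropanoyl)phenyl]piperidine-1-carboxylate
Product: 17 (R)-7-hydroxy-5-methoxy-2-phenyl-8-(piperidin-2-yl)-4H-chromen-4-one, via amino diketone trifluoroacetate 16 (not isolated)
Conditions: CF3CO2H/CH2Cl2 (1:1), 0 → 40 °C; then NaHCO3 (aq), 0 °C
Reagents that add atoms: none
Why: Acidolysis of the tert-butyl carbamate and acid-catalysed cyclodehydration of the o-hydroxyaryl 1,3-diketone (last stage of the Baker–Venkataraman flavone synthesis), in which only the hydroxyl between the acyl group and the piperidine is ortho to the diketone so that a single chromone with the piperidine on C8 can form, the non-nucleophilic acid spares the 5-OMe ether, and the protonated amine cannot leave by a quinone-methide pathway, so the stereocentre should be kept.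

Compound list
1 | (R)-2-[1-(tert-butoxycarbonyl)piperidin-2-yl]acetic acid | OC(=O)C[C@H]1CCCCN1C(=O)OC(C)(C)C | starting material
2 | methyl (E)-3-methoxybut-2-enoate | COC(=O)/C=C(/OC)C | starting material
3 | tert-butyl (R)-2-[2-(1H-imidazol-1-yl)-2-oxoethyl]piperidine-1-carboxylate (acyl imidazolide) | O=C(C[C@H]1CCCCN1C(=O)OC(C)(C)C)n1ccnc1 | intermediate
4 | lithium 1,3-dimethoxybuta-1,3-dien-1-olate (γ-dienolate of 2) | C=C(OC)C=C(OC)O[Li] | intermediate
5 | methyl (R,E)-6-[1-(tert-butoxycarbonyl)piperidin-2-yl]-3-methoxy-5-oxohex-2-enoate | COC(=O)/C=C(/OC)CC(=O)C[C@H]1CCCCN1C(=O)OC(C)(C)C | intermediate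
6 | dilithium salt of 5 deprotonated at C4 and C6 | [Li+].[Li+].COC(=O)/C=C(/OC)[CH-]C(=O)[CH-][C@H]1CCCCN1C(=O)OC(C)(C)C | intermediate
7 | lithium 6-[(R)-1-(tert-butoxycarbonyl)piperidin-2-yl]-3-methoxy-5-oxocyclohexa-1,3-dien-1-olate (ring closed, not yet aromatic, either configuration at C6) | COC1=CC(=O)C([C@H]2CCCCN2C(=O)OC(C)(C)C)C(O[Li])=C1 | intermediate
8 | tert-butyl (R)-2-(2,6-dihydroxy-4-methoxyphenyl)piperidine-1-carboxylate | COc1cc(O)c([C@H]2CCCCN2C(=O)OC(C)(C)C)c(O)c1 | intermediate
9 | tert-butyl (R)-2-(2,6-dihydroxy-3-iodo-4-methoxyphenyl)piperidine-1-carboxylate | COc1cc(O)c([C@H]2CCCCN2C(=O)OC(C)(C)C)c(O)c1I | intermediate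
10 | tributyl(1-ethoxyvinyl)stannane | CCCC[Sn](CCCC)(CCCC)C(=C)OCC | starting material
11 | tert-butyl (R)-2-[3-(1-ethoxyvinyl)-2,6-dihydroxy-4-methoxyphenyl]piperidine-1-carboxylate | CCOC(=C)c1c(OC)cc(O)c([C@H]2CCCCN2C(=O)OC(C)(C)C)c1O | intermediate
12 | tert-butyl (R)-2-(3-acetyl-2,6-dihydroxy-4-methoxyphenyl)piperidine-1-carboxylate | CC(=O)c1c(OC)cc(O)c([C@H]2CCCCN2C(=O)OC(C)(C)C)c1O | intermediate
13 | benzoyl chloride | O=C(Cl)c1ccccc1 | starting material
14 | trilithium salt of 12 (both phenoxides and the methyl ketone enolate) | [Li]OC(=C)c1c(OC)cc(O[Li])c([C@H]2CCCCN2C(=O)OC(C)(C)C)c1O[Li] | intermediate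
15 | tert-butyl (R)-2-[2,6-dihydroxy-4-methoxy-3-(3-oxo-3-phenylpropanoyl)phenyl]piperidine-1-carboxylate | O=C(CC(=O)c1ccccc1)c1c(OC)cc(O)c([C@H]2CCCCN2C(=O)OC(C)(C)C)c1O | intermediate
16 | 1-{2,4-dihydroxy-6-methoxy-3-[(R)-piperidin-2-yl]phenyl}-3-phenylpropane-1,3-dione (present as its trifluoroacetate salt) | O=C(CC(=O)c1ccccc1)c1c(OC)cc(O)c([C@H]2CCCCN2)c1O | intermediate
17 | (R)-7-hydroxy-5-methoxy-2-phenyl-8-(piperidin-2-yl)-4H-chromen-4-one | COc1cc(O)c([C@H]2CCCCN2)c2oc(-c3ccccc3)cc(=O)c12 | target

Total step count: 6
Longest linear sequence: 6 steps (1 → 5 → 8 → 9 → 12 → 15 → 17)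

Steps most likely to fail

Step 2. Three processes threaten it: acylation through the ketone-enolate oxygen (lactonisation) instead of through C6; β-elimination of the carbamate nitrogen from the C6 carbanion, which opens the piperidine and erases the configuration; and slow closure onto an ester that the C4 anion deactivates. The fallback gives up the de novo construction of ring A; it sets out from benzoyl chloride 13 and comes back at the target 17. Commercial 1-(2,4-dihydroxy-6-methoxyphenyl)ethanone is C-benzoylated with 13 (LiN(SiMe3)2, THF, −78 °C) to 1-(2,4-dihydroxy-6-methoxyphenyl)-3-phenylpropane-1,3-dione F1, which is cyclodehydrated (H2SO4, AcOH, 95 °C) to 7-hydroxy-5-methoxy-2-phenyl-4H-chromen-4-one F2. Piperidine is N-chlorinated (N-chlorosuccinimide) to 1-chloropiperidine F3 and dehydrochlorinated (KOH, EtOH) to 2,3,4,5-tetrahydropyridine F4. A phenolic Mannich reaction of F2 with F4 (aqueous MeOH, 60 °C), expected mainly at C8, should give racemic 7-hydroxy-5-methoxy-2-phenyl-8-(piperidin-2-yl)-4H-chromen-4-one F5. Resolution on a chiral stationary phase, or through a diastereomeric salt with a dibenzoyltartaric acid, separates 17 from its (S)-enantiomer F6.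

Step 4. Oxidative addition to the electron-rich, doubly ortho-substituted aryl iodide may be slow, so that protodestannylation of the stannane by the free phenols and reductive deiodination take over. The fallback replaces the palladium coupling by an aryllithium acylation; it sets out from 9 and comes back at 17. Both phenols of 9 are protected (chloromethyl methyl ether, iPr2NEt, CH2Cl2) to give tert-butyl (R)-2-[3-iodo-4-methoxy-2,6-bis(methoxymethoxy)phenyl]piperidine-1-carboxylate F7. Iodine–lithium exchange (n-BuLi, THF, −78 °C) and trapping with N-methoxy-N-methylacetamide should give tert-butyl (R)-2-[3-acetyl-4-methoxy-2,6-bis(methoxymethoxy)phenyl]piperidine-1-carboxylate F8. Enolate benzoylation with 13 (LiN(SiMe3)2, THF, −78 °C) gives tert-butyl (R)-2-[4-methoxy-2,6-bis(methoxymethoxy)-3-(3-oxo-3-phenylpropanoyl)phenyl]piperidine-1-carboxylate F9. HCl in MeOH (50 °C) then removes both acetals and the carbamate and closes ring C to 17 after neutralisation.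

Step 5. The acid chloride may be taken by the unhindered phenoxide oxygen para to the acetyl group instead of by the enolate carbon, or the diketone enolate may be acylated a second time. The fallback accepts O-acylation and moves the acyl group afterwards; it sets out from 12 and comes back at 15. Both phenols of 12 are benzoylated with 13 (NaH, THF, 0 → 20 °C) to tert-butyl (R)-2-[3-acetyl-2,6-bis(benzoyloxy)-4-methoxyphenyl]piperidine-1-carboxylate F10. KOC(CH3)3 in THF brings about the Baker–Venkataraman shift of the benzoyl group from the oxygen ortho to the acetyl group onto the enolate carbon, giving tert-butyl (R)-2-[6-(benzoyloxy)-2-hydroxy-4-methoxy-3-(3-oxo-3-phenylpropanoyl)phenyl]piperidine-1-carboxylate F11. K2CO3 in MeOH cleaves the remaining benzoate to give 15.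

Further compounds
F1 | step 2 | 1-(2,4-dihydroxy-6-methoxyphenyl)-3-phenylpropane-1,3-dione | COc1cc(O)cc(O)c1C(=O)CC(=O)c1ccccc1
F2 | step 2 | 7-hydroxy-5-methoxy-2-phenyl-4H-chromen-4-one | COc1cc(O)cc2oc(-c3ccccc3)cc(=O)c12
F3 | step 2 | 1-chloropiperidine | ClN1CCCCC1
F4 | step 2 | 2,3,4,5-tetrahydropyridine | C1CCN=CC1
F5 | step 2 | racemic 7-hydroxy-5-methoxy-2-phenyl-8-(piperidin-2-yl)-4H-chromen-4-one | COc1cc(O)c(C2CCCCN2)c2oc(-c3ccccc3)cc(=O)c12
F6 | step 2 | (S)-7-hydroxy-5-methoxy-2-phenyl-8-(piperidin-2-yl)-4H-chromen-4-one | COc1cc(O)c([C@@H]2CCCCN2)c2oc(-c3ccccc3)cc(=O)c12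
F7 | step 4 | tert-butyl (R)-2-[3-iodo-4-methoxy-2,6-bis(methoxymethoxy)phenyl]piperidine-1-carboxylate | COc1cc(OCOC)c([C@H]2CCCCN2C(=O)OC(C)(C)C)c(OCOC)c1I
F8 | step 4 | tert-butyl (R)-2-[3-acetyl-4-methoxy-2,6-bis(methoxymethoxy)phenyl]piperidine-1-carboxylate | CC(=O)c1c(OC)cc(OCOC)c([C@H]2CCCCN2C(=O)OC(C)(C)C)c1OCOC
F9 | step 4 | tert-butyl (R)-2-[4-methoxy-2,6-bis(methoxymethoxy)-3-(3-oxo-3-phenylpropanoyl)phenyl]piperidine-1-carboxylate | O=C(CC(=O)c1ccccc1)c1c(OC)cc(OCOC)c([C@H]2CCCCN2C(=O)OC(C)(C)C)c1OCOC
F10 | step 5 | tert-butyl (R)-2-[3-acetyl-2,6-bis(benzoyloxy)-4-methoxyphenyl]piperidine-1-carboxylate | CC(=O)c1c(OC)cc(OC(=O)c2ccccc2)c([C@H]3CCCCN3C(=O)OC(C)(C)C)c1OC(=O)c1ccccc1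
F11 | step 5 | tert-butyl (R)-2-[6-(benzoyloxy)-2-hydroxy-4-methoxy-3-(3-oxo-3-phenylpropanoyl)phenyl]piperidine-1-carboxylate | O=C(CC(=O)c1ccccc1)c1c(OC)cc(OC(=O)c2ccccc2)c([C@H]3CCCCN3C(=O)OC(C)(C)C)c1O
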